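**Retrosynthetic overview**
1. Olivil monoacetate ⇐ hydrogenolysis (benzylic epoxide C–O, two benzyl ethers) ⇐ spiro-epoxide ⇐ epoxidation anti to CH2OAc ⇐ enantiopure acetate ⇐ lipase acetylation of the racemic 2,3-trans alcohol ⇐ ester reduction ⇐ Krapcho removal of one ester from a 3,3-diester.
2. Key disconnection: the 2-aryl-4-arylidene oxolane-3,3-diester is cut at O1–C2, C3–C4 and the benzylic carbon–aryl bond into lithium propargyl alkoxide, an arylidene malonate and an aryl iodide, joined in one pot under zerovalent palladium.
3. Feature used: in the ring O1–C2(aryl)–C3(CH2OAc)–C4(OH)(CH2Ar)–C5H2, the chain O1–C5–C4–benzylic CH2 is the skeleton of propargyl alcohol; C2, C3 and the CH2OAc carbon are the β-carbon, α-carbon and one carboxyl carbon of an arylidene malonate.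
4. Ring order: only the oxolane is built (key step). The stereocentres follow as C3 (trans to C2 by equilibration), C2/C3 absolute (lipase) and C4 (face of epoxidation).

Key step: step 4

Remark on drawing: racemic compounds are drawn as the enantiomer that is carried on.
Assumption: Burkholderia cepacia lipase is taken to acylate the (2S,3R)-alcohol faster. Should it prefer the mirror image, the unreacted (2S,3R)-alcohol would be recovered past half conversion and acetylated with Ac2O/pyridine to the same acetate.

**Step 1**
Reactants: 1 vanillin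
Product: 2 4-(benzyloxy)-3-methoxybenzaldehyde
Conditions: BnBr, K2CO3, DMF, rt
Reagents that add atoms: benzyl bromide, BrCc1ccccc1
Why: Williamson ether synthesis, in which the phenoxide formed by K2CO3 displaces bromide from benzyl bromide while the aldehyde is untouched.

**Step 2**
Reactants: 2 4-(benzyloxy)-3-methoxybenzaldehyde; 3 diethyl malonate
Product: 4 diethyl 2-{[4-(benzyloxy)-3-methoxyphenyl]methylidene}malonate
Conditions: piperidine (cat.), AcOH (cat.), toluene, reflux, Dean–Stark
Reagents that add atoms: none
Why: Knoevenagel condensation under piperidinium acetate catalysis, driven to the arylidene malonate by azeotropic removal of water; no stereocentre is formed.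

**Step 3**
Reactants: 5 4-iodo-2-methoxyphenol
Product: 6 1-(benzyloxy)-4-iodo-2-methoxybenzene
Conditions: BnBr, K2CO3, DMF, rt
Reagents that add atoms: benzyl bromide, BrCc1ccccc1
Why: Williamson ether synthesis on the phenol; the aryl iodide is inert to carbonate and to benzyl bromide.

**Step 4**
Reactants: 7 propargyl alcohol; 4 diethyl 2-{[4-(benzyloxy)-3-methoxyphenyl]methylidene}malonate; 6 1-(benzyloxy)-4-iodo-2-methoxybenzene
Product: 10 diethyl (2RS,4Z)-2-[4-(benzyloxy)-3-methoxyphenyl]-4-{[4-(benzyloxy)-3-methoxyphenyl]methylidene}oxolane-3,3-dicarboxylate (racemic), via lithium prop-2-yn-1-olate 8 (not isolated), via lithium malonate oxa-Michael adduct 9 (not isolated)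
Conditions: n-BuLi (1.0 equiv), THF, 0 °C; then 4, rt; then 6 and PdCl2(PPh3)2 (5 mol %, reduced beforehand with n-BuLi, 10 mol %, to zerovalent palladium), THF–DMSO, rt
Reagents that add atoms: none
Why: The lithium alkoxide adds reversibly to the arylidene malonate (oxa-Michael, O1–C2) and gives a malonate carbanion five atoms from the alkyne; zerovalent palladium inserts into the C–I bond of 6, the arylpalladium iodide binds the alkyne, the carbanion attacks the bound alkyne on the side opposite to palladium (C3–C4), and reductive elimination from the vinyl(aryl)palladium forms the benzylic carbon–aryl bond and returns zerovalent palladium. The closest known reaction type is the palladium-mediated three-component coupling of propargyl alkoxides, alkylidene malonates and aryl halides to 4-arylidene tetrahydrofurans. The oxolane closes in the 5-exo-dig mode. C2 is the only new stereocentre and forms racemic because nothing chiral is present, while the alkene geometry (aryl cis to C5H2) follows from the anti carbopalladation. The step needs cyclisation to outrun direct coupling of the aryl iodide with the alkyne terminus or the alkoxide; the soft, doubly stabilised carbanion held five atoms from the alkyne and the copper-free, DMSO-containing medium should secure this.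

**Step 5**
Reactants: 10 diethyl (2RS,4Z)-2-[4-(benzyloxy)-3-methoxyphenyl]-4-{[4-(benzyloxy)-3-methoxyphenyl]methylidene}oxolane-3,3-dicarboxylate
Product: 11 ethyl (2RS,3RS,4Z)-2-[4-(benzyloxy)-3-methoxyphenyl]-4-{[4-(benzyloxy)-3-methoxyphenyl]methylidene}oxolane-3-carboxylate (racemic, aryl and ester trans)
Conditions: LiCl, H2O, DMSO, 150 °C
Reagents that add atoms: none
Why: Krapcho dealkoxycarbonylation, in which chloride dealkylates one ethyl ester, the carboxylate loses CO2 and the ester dienolate is protonated at the α-carbon so that the alkene stays conjugated with its aryl ring; the acidic, allylic C3–H should equilibrate in the hot, weakly basic medium to the more stable isomer with the ester trans to the C2 aryl group.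

**Step 6**
Reactants: 11 ethyl (2RS,3RS,4Z)-2-[4-(benzyloxy)-3-methoxyphenyl]-4-{[4-(benzyloxy)-3-methoxyphenyl]methylidene}oxolane-3-carboxylate
Product: 12 [(2RS,3SR,4Z)-2-[4-(benzyloxy)-3-methoxyphenyl]-4-{[4-(benzyloxy)-3-methoxyphenyl]methylidene}oxolan-3-yl]methanol (racemic, 2,3-trans)
Conditions: LiAlH4, THF, 0 °C
Reagents that add atoms: none
Why: Hydride reduction of the ester to the primary alcohol, which at 0 °C should be faster than enolisation so that the trans C2/C3 relationship is kept, and which leaves the styrenyl alkene and the benzyl ethers alone.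

**Step 7**
Reactants: 12 [(2RS,3SR,4Z)-2-[4-(benzyloxy)-3-methoxyphenyl]-4-{[4-(benzyloxy)-3-methoxyphenyl]methylidene}oxolan-3-yl]methanol
Product: 13 [(2S,3R,4Z)-2-[4-(benzyloxy)-3-methoxyphenyl]-4-{[4-(benzyloxy)-3-methoxyphenyl]methylidene}oxolan-3-yl]methyl acetate
Conditions: Burkholderia cepacia lipase (lipase PS), vinyl acetate, t-BuOMe, 30 °C, stopped below half conversion; chromatography
Reagents that add atoms: vinyl acetate, CC(=O)OC=C
Why: Lipase-catalysed kinetic resolution by irreversible transesterification with vinyl acetate, in which the enzyme acylates one enantiomer of the primary alcohol faster, so that stopping early should give the acetate as the (2S,3R) enantiomer and install the acetate of the target in the same operation.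

**Step 8**
Reactants: 13 [(2S,3R,4Z)-2-[4-(benzyloxy)-3-methoxyphenyl]-4-{[4-(benzyloxy)-3-methoxyphenyl]methylidene}oxolan-3-yl]methyl acetate
Product: 14 [(2R,3S,6S,7R)-2,6-bis[4-(benzyloxy)-3-methoxyphenyl]-1,5-dioxaspiro[2.4]heptan-7-yl]methyl acetate (epoxide oxygen trans to the CH2OAc arm)
Conditions: dimethyldioxirane, acetone, 0 °C; crude epoxide used directly
Reagents that add atoms: dimethyldioxirane, CC1(C)OO1
Why: Epoxidation by a dioxirane under neutral conditions that spare the acid-labile, electron-rich aryl epoxide; the reagent should approach the exocyclic alkene on the face opposite the adjacent C3 CH2OAc arm, which places the C4 oxygen trans to that arm as in the target.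

**Step 9**
Reactants: 14 [(2R,3S,6S,7R)-2,6-bis[4-(benzyloxy)-3-methoxyphenyl]-1,5-dioxaspiro[2.4]heptan-7-yl]methyl acetate
Product: 15 olivil monoacetate, [(2S,3R,4S)-4-hydroxy-2-(4-hydroxy-3-methoxyphenyl)-4-[(4-hydroxy-3-methoxyphenyl)methyl]oxolan-3-yl]methyl acetate
Conditions: H2 (1 atm), 10% Pd/C, EtOAc, rt
Reagents that add atoms: none
Why: Heterogeneous catalytic hydrogenolysis, which cleaves the benzylic C–O bond of the epoxide (the tertiary C4–O bond and its configuration remain) and both benzyl aryl ethers, while the cyclic benzylic ether C2–O1 and the acetate should persist under neutral conditions at low pressure.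

**Compound list**
1 | vanillin | COc1cc(C=O)ccc1O | starting material
2 | 4-(benzyloxy)-3-methoxybenzaldehyde | COc1cc(C=O)ccc1OCc1ccccc1 | intermediate
3 | diethyl malonate | CCOC(=O)CC(=O)OCC | starting material
4 | diethyl 2-{[4-(benzyloxy)-3-methoxyphenyl]methylidene}malonate | CCOC(=O)C(=Cc1ccc(OCc2ccccc2)c(OC)c1)C(=O)OCC | intermediate
5 | 4-iodo-2-methoxyphenol | COc1cc(I)ccc1O | starting material
6 | 1-(benzyloxy)-4-iodo-2-methoxybenzene | COc1cc(I)ccc1OCc1ccccc1 | intermediate
7 | propargyl alcohol | C#CCO | starting material
8 | lithium prop-2-yn-1-olate | [Li+].[O-]CC#C | intermediate (not isolated)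
9 | lithium enolate of diethyl 2-{[4-(benzyloxy)-3-methoxyphenyl](prop-2-yn-1-yloxy)methyl}malonate (racemic) | [Li+].CCOC(=O)[C-](C(=O)OCC)C(OCC#C)c1ccc(OCc2ccccc2)c(OC)c1 | intermediate (not isolated)
10 | diethyl (2RS,4Z)-2-[4-(benzyloxy)-3-methoxyphenyl]-4-{[4-(benzyloxy)-3-methoxyphenyl]methylidene}oxolane-3,3-dicarboxylate (racemic; 2R drawn) | COc1cc(/C=C2\CO[C@H](c3ccc(OCc4ccccc4)c(OC)c3)C2(C(=O)OCC)C(=O)OCC)ccc1OCc1ccccc1 | intermediate
11 | ethyl (2RS,3RS,4Z)-2-[4-(benzyloxy)-3-methoxyphenyl]-4-{[4-(benzyloxy)-3-methoxyphenyl]methylidene}oxolane-3-carboxylate (racemic, 2,3-trans; 2S,3S drawn) | COc1cc(/C=C2\CO[C@H](c3ccc(OCc4ccccc4)c(OC)c3)[C@H]2C(=O)OCC)ccc1OCc1ccccc1 | intermediate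
12 | [(2RS,3SR,4Z)-2-[4-(benzyloxy)-3-methoxyphenyl]-4-{[4-(benzyloxy)-3-methoxyphenyl]methylidene}oxolan-3-yl]methanol (racemic, 2,3-trans; 2S,3R drawn) | COc1cc(/C=C2\CO[C@H](c3ccc(OCc4ccccc4)c(OC)c3)[C@H]2CO)ccc1OCc1ccccc1 | intermediate
13 | [(2S,3R,4Z)-2-[4-(benzyloxy)-3-methoxyphenyl]-4-{[4-(benzyloxy)-3-methoxyphenyl]methylidene}oxolan-3-yl]methyl acetate | COc1cc(/C=C2\CO[C@H](c3ccc(OCc4ccccc4)c(OC)c3)[C@H]2COC(C)=O)ccc1OCc1ccccc1 | intermediate
14 | [(2R,3S,6S,7R)-2,6-bis[4-(benzyloxy)-3-methoxyphenyl]-1,5-dioxaspiro[2.4]heptan-7-yl]methyl acetate | COc1cc([C@H]2O[C@@]23CO[C@H](c4ccc(OCc5ccccc5)c(OC)c4)[C@H]3COC(C)=O)ccc1OCc1ccccc1 | intermediate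
15 | olivil monoacetate, [(2S,3R,4S)-4-hydroxy-2-(4-hydroxy-3-methoxyphenyl)-4-[(4-hydroxy-3-methoxyphenyl)methyl]oxolan-3-yl]methyl acetate | COc1cc(C[C@@]2(O)CO[C@H](c3ccc(O)c(OC)c3)[C@H]2COC(C)=O)ccc1O | target

**Step count**
Total steps: 9. Longest linear sequence: 8 steps (vanillin, steps 1, 2, 4, 5, 6, 7, 8, 9).

**Steps most likely to fail**

Step 5. The dienolate may be protonated under kinetic control, which would put the ester cis to the aryl group. Alternatively, on long heating with the base that builds up, the alkene may move into the ring. The fallback sets out from 10 and returns at 11, and separates decarboxylation from the setting of C3. Half-saponification (KOH, 1 equiv, EtOH–H2O, rt) would give the malonic half-acid F2. Warming F2 in toluene would let CO2 leave through the cyclic six-membered transition state without a free dienolate, so the alkene stays exocyclic, and would give ester 11 mixed with its 2,3-cis epimer F3. Catalytic DBU in toluene at room temperature, where α-protonation of the dienolate outruns γ-protonation, would then move F3 over to the trans ester 11.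

Step 8. Facial selectivity may be poor because the C3 arm can lie pseudo-equatorial, and the electron-rich aryl epoxide may open under traces of acid during handling. The fallback sets out from 13 and returns at 15. OsO4 (cat.) with N-methylmorpholine N-oxide in acetone–water, a bulkier reagent, would dihydroxylate the alkene on the face opposite the CH2OAc arm and give the stable [(2S,3R,4S)-2-[4-(benzyloxy)-3-methoxyphenyl]-4-{(R)-[4-(benzyloxy)-3-methoxyphenyl](hydroxy)methyl}-4-hydroxyoxolan-3-yl]methyl acetate F4. Carbonyldiimidazole in CH2Cl2 would close its cyclic carbonate F5. Hydrogenolysis of F5 under the conditions of step 9 would cleave the benzylic carbonate C–O bond (the tertiary carbonic half-ester then loses CO2) and the benzyl ethers, and would give 15.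

Step 4. With the electron-rich arylidene malonate the oxa-Michael equilibrium may lie on the side of free alkoxide, so that the arylpalladium iodide is consumed by direct coupling at the alkyne terminus before the carbanion cyclises. The fallback sets out from 6 and 7 and returns at 10, and makes that aryl–alkyne bond on purpose first. Sonogashira coupling (PdCl2(PPh3)2, CuI, Et3N, rt) would give 3-[4-(benzyloxy)-3-methoxyphenyl]prop-2-yn-1-ol F1. F1 and 4 with catalytic t-BuOK in THF–DMSO would then undergo oxa-Michael addition and base-mediated 5-exo-dig carbocyclisation of the malonate carbanion onto the aryl-activated alkyne. Protonation of the rapidly inverting α-aryl vinyl anion should give the less crowded alkene, which is 10. The alkene geometry is in any case without consequence, because the benzylic carbon ends as CH2.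

**Further compounds**
F1 | step 4 | 3-[4-(benzyloxy)-3-methoxyphenyl]prop-2-yn-1-ol | COc1cc(C#CCO)ccc1OCc1ccccc1
F2 | step 5 | (2RS,4Z)-2-[4-(benzyloxy)-3-methoxyphenyl]-4-{[4-(benzyloxy)-3-methoxyphenyl]methylidene}-3-(ethoxycarbonyl)oxolane-3-carboxylic acid (racemic, C3 configuration open) | COc1cc(/C=C2\CO[C@H](c3ccc(OCc4ccccc4)c(OC)c3)C2(C(=O)O)C(=O)OCC)ccc1OCc1ccccc1
F3 | step 5 | ethyl (2RS,3SR,4Z)-2-[4-(benzyloxy)-3-methoxyphenyl]-4-{[4-(benzyloxy)-3-methoxyphenyl]methylidene}oxolane-3-carboxylate (racemic, 2,3-cis) | COc1cc(/C=C2\CO[C@H](c3ccc(OCc4ccccc4)c(OC)c3)[C@@H]2C(=O)OCC)ccc1OCc1ccccc1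
F4 | step 8 | [(2S,3R,4S)-2-[4-(benzyloxy)-3-methoxyphenyl]-4-{(R)-[4-(benzyloxy)-3-methoxyphenyl](hydroxy)methyl}-4-hydroxyoxolan-3-yl]methyl acetate | COc1cc([C@@H](O)[C@@]2(O)CO[C@H](c3ccc(OCc4ccccc4)c(OC)c3)[C@H]2COC(C)=O)ccc1OCc1ccccc1
F5 | step 8 | cyclic carbonate of F4 across the C4 oxygen and the benzylic oxygen (spiro-fused 1,3-dioxolan-2-one) | COc1cc([C@H]2OC(=O)O[C@@]23CO[C@H](c4ccc(OCc5ccccc5)c(OC)c4)[C@H]3COC(C)=O)ccc1OCc1ccccc1
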